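**Retrosynthetic overview**
1. Feature: in ring A the ether oxygen O1 sits on C8a and the ketone carbon C4 on the neighbouring C4a, which is flanked by the C5 methoxyl. Both ortho bonds (C8a–O1 and C4a–C4) are cut at once, as insertion of 3,4,5-trimethoxybenzyne into the carboxyl C–O bond of a stereodefined acid.
2. Ring C is the only ring formed. It closes last at O1–C2 by intramolecular Mitsunobu etherification with inversion at the benzylic carbon, and the ring B benzyl ethers are then removed.
3. The acid (C2, C3, C4 and ring B) comes from an Evans syn glycolate aldol on 3,5-bis(benzyloxy)-4-methoxybenzaldehyde, which sets C3 as R and the benzylic centre as S for the later inversion to R.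
4. The aryne precursor comes from 3,4,5-trimethoxyphenol by ortho-bromination, O-silylation, retro-Brook shift and triflation. Rings A and B are bought.

Key step: step 11

Remark: the benzylic oxygen is carried as a triisopropylsilyl ether, chosen over smaller silyl groups because it must survive CsF in THF at 125 °C; imide 13 is made in one step in case it is not stocked.

**Step 1**
Reactants: 1 3,4,5-trimethoxyphenol
Product: 2 2-bromo-3,4,5-trimethoxyphenol
Conditions: NBS (1.0 equiv), CH2Cl2, −78 °C to 0 °C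
Reagents that add atoms: N-bromosuccinimide, O=C1CCC(=O)N1Br
Why: Electrophilic aromatic bromination can only occur at the two equivalent positions ortho to the hydroxyl (para is blocked by methoxyl), and one equivalent of NBS in the cold should stop at the monobromide.

**Step 2**
Reactants: 2 2-bromo-3,4,5-trimethoxyphenol
Product: 3 (2-bromo-3,4,5-trimethoxyphenoxy)trimethylsilane
Conditions: HMDS, THF, reflux; evaporate, use crude
Reagents that add atoms: hexamethyldisilazane, C[Si](C)(C)N[Si](C)(C)C
Why: O-silylation of the phenol with hexamethyldisilazane gives the aryl silyl ether with ammonia as the only by-product.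

**Step 3**
Reactants: 3 (2-bromo-3,4,5-trimethoxyphenoxy)trimethylsilane
Product: 6 3,4,5-trimethoxy-2-(trimethylsilyl)phenyl trifluoromethanesulfonate, via aryllithium 4 (not isolated), via lithium silylphenoxide 5 (not isolated)
Conditions: n-BuLi, THF, −78 °C; then Tf2O, −78 °C to rt
Reagents that add atoms: trifluoromethanesulfonic anhydride, O=S(=O)(OS(=O)(=O)C(F)(F)F)C(F)(F)F
Why: Bromine–lithium exchange gives an aryllithium next to the silyloxy group that undergoes the anionic 1,3 O-to-C silyl shift (retro-Brook rearrangement), and the phenoxide so formed is triflated to the ortho-silylaryl triflate.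

**Step 4**
Reactants: 7 methyl 3,5-dihydroxy-4-methoxybenzoate
Product: 8 methyl 3,5-bis(benzyloxy)-4-methoxybenzoate
Conditions: BnBr, K2CO3, DMF, 60 °C
Reagents that add atoms: benzyl bromide, BrCc1ccccc1
Why: Williamson etherification of both phenols under carbonate conditions leaves the methyl ester untouched.

**Step 5**
Reactants: 8 methyl 3,5-bis(benzyloxy)-4-methoxybenzoate
Product: 9 [3,5-bis(benzyloxy)-4-methoxyphenyl]methanol
Conditions: LiAlH4, THF, 0 °C to rt; aqueous NaOH work-up
Reagents that add atoms: none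
Why: Hydride reduction of the ester gives the primary benzylic alcohol, and the aryl ethers are inert.

**Step 6**
Reactants: 9 [3,5-bis(benzyloxy)-4-methoxyphenyl]methanol
Product: 10 3,5-bis(benzyloxy)-4-methoxybenzaldehyde
Conditions: activated MnO2, CH2Cl2, rt
Reagents that add atoms: none
Why: MnO2 oxidises benzylic alcohols selectively to the aldehyde without over-oxidation.

**Step 7**
Reactants: 11 (R)-4-benzyloxazolidin-2-one; 12 methoxyacetyl chloride
Product: 13 (R)-4-benzyl-3-(2-methoxyacetyl)oxazolidin-2-one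
Conditions: n-BuLi, THF, −78 °C; then 12, −78 °C to 0 °C
Reagents that add atoms: none
Why: N-acylation of the lithiated oxazolidinone with the acid chloride gives the glycolate imide and does not touch the auxiliary stereocentre.

**Step 8**
Reactants: 13 (R)-4-benzyl-3-(2-methoxyacetyl)oxazolidin-2-one; 10 3,5-bis(benzyloxy)-4-methoxybenzaldehyde
Product: 15 (R)-4-benzyl-3-[(2R,3S)-3-[3,5-bis(benzyloxy)-4-methoxyphenyl]-3-hydroxy-2-methoxypropanoyl]oxazolidin-2-one, via dibutylboron Z-enolate 14 (not isolated)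
Conditions: Bu2BOTf, Et3N, CH2Cl2, 0 °C; then 10, −78 °C to 0 °C; then pH 7 buffer, MeOH, H2O2
Reagents that add atoms: none
Why: In this Evans syn aldol the Z boron enolate reacts through a Zimmerman–Traxler chair on the enolate face away from the benzyl group of the (R)-auxiliary, which sets C2 as R and C3 as S together.

**Step 9**
Reactants: 15 (R)-4-benzyl-3-[(2R,3S)-3-[3,5-bis(benzyloxy)-4-methoxyphenyl]-3-hydroxy-2-methoxypropanoyl]oxazolidin-2-one
Product: 16 (R)-4-benzyl-3-[(2R,3S)-3-[3,5-bis(benzyloxy)-4-methoxyphenyl]-2-methoxy-3-(triisopropylsilyloxy)propanoyl]oxazolidin-2-one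
Conditions: TIPSOTf, 2,6-lutidine, CH2Cl2, 0 °C to rt
Reagents that add atoms: triisopropylsilyl trifluoromethanesulfonate, CC(C)[Si](OS(=O)(=O)C(F)(F)F)(C(C)C)C(C)C
Why: Silylation of the hindered secondary alcohol with the silyl triflate and a hindered base is non-epimerising and installs a silyl ether that resists fluoride better than smaller ones.

**Step 10**
Reactants: 16 (R)-4-benzyl-3-[(2R,3S)-3-[3,5-bis(benzyloxy)-4-methoxyphenyl]-2-methoxy-3-(triisopropylsilyloxy)propanoyl]oxazolidin-2-one
Product: 17 (2R,3S)-3-[3,5-bis(benzyloxy)-4-methoxyphenyl]-2-methoxy-3-(triisopropylsilyloxy)propanoic acid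
Conditions: LiOH, H2O2, THF/H2O, 0 °C; then Na2SO3; then 1 M HCl to pH 3
Reagents that add atoms: hydrogen peroxide, OO
Why: Lithium hydroperoxide attacks the exocyclic imide carbonyl selectively (auxiliary hydrolysis), and the cold, weakly basic medium should not epimerise the alpha-methoxy centre.

**Step 11**
Reactants: 6 3,4,5-trimethoxy-2-(trimethylsilyl)phenyl trifluoromethanesulfonate; 17 (2R,3S)-3-[3,5-bis(benzyloxy)-4-methoxyphenyl]-2-methoxy-3-(triisopropylsilyloxy)propanoic acid
Product: 19 (2R,3S)-3-[3,5-bis(benzyloxy)-4-methoxyphenyl]-1-(2-hydroxy-4,5,6-trimethoxyphenyl)-2-methoxy-3-(triisopropylsilyloxy)propan-1-one, via 3,4,5-trimethoxybenzyne 18 (not isolated)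
Conditions: 6 (1.5 equiv), CsF (4 equiv), THF, 125 °C, sealed tube
Reagents that add atoms: none
Why: Fluoride attacks the trimethylsilyl group of 6 and expels triflate to give aryne 18; the cesium carboxylate of 17 adds through oxygen to the aryne carbon remote from the adjacent methoxyl, the aryl anion formed beside that methoxyl adds to the ester carbonyl, and collapse of the four-membered alkoxide moves the acyl group from oxygen to carbon, so that C8a–O1 and C4a–C4 (flavanone numbering) form by net insertion into the acyl C–O bond. The closest known reaction type is the CsF-mediated insertion of arynes into the C–O bond of carboxylic acids in hot THF to give ortho-hydroxyaryl ketones, in essence an anionic Fries-type 1,3 O-to-C acyl shift. No ring is closed and no stereocentre is created; C2 and C3 are only carried through, and C2 is shielded from enolisation because the acyl group is a carboxylate before the insertion and a phenoxide-conjugated ketone after it. The selectivity needed is regiochemical, and it is secured by the methoxyl next to the aryne, whose inductive pull directs the oxygen nucleophile to the distal carbon (future C8a) and places the carbanion, and hence the acyl group, at the carbon beside it (future C4a, next to the C5 methoxyl). Acyl transfer must also outrun protonation of the aryl anion, which the high temperature and the absence of protic additives favour, and the triisopropylsilyl ether is expected to resist the poorly soluble CsF.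

**Step 12**
Reactants: 19 (2R,3S)-3-[3,5-bis(benzyloxy)-4-methoxyphenyl]-1-(2-hydroxy-4,5,6-trimethoxyphenyl)-2-methoxy-3-(triisopropylsilyloxy)propan-1-one
Product: 20 (2R,3S)-3-[3,5-bis(benzyloxy)-4-methoxyphenyl]-3-hydroxy-1-(2-hydroxy-4,5,6-trimethoxyphenyl)-2-methoxypropan-1-one
Conditions: HF·pyridine, pyridine, THF, 0 °C to rt
Reagents that add atoms: none
Why: Fluoride-driven Si–O cleavage in a buffered, non-basic medium frees the benzylic alcohol without retro-aldol cleavage or beta-elimination of the beta-hydroxy ketone, and benzyl ethers are inert.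

**Step 13**
Reactants: 20 (2R,3S)-3-[3,5-bis(benzyloxy)-4-methoxyphenyl]-3-hydroxy-1-(2-hydroxy-4,5,6-trimethoxyphenyl)-2-methoxypropan-1-one
Product: 21 (2R,3R)-2-[3,5-bis(benzyloxy)-4-methoxyphenyl]-3,5,6,7-tetramethoxychroman-4-one
Conditions: PPh3, DIAD, THF, 0 °C to rt
Reagents that add atoms: none
Why: In this intramolecular Mitsunobu etherification the chelated phenol displaces the benzylic oxyphosphonium group in a 6-exo-tet SN2 closure with inversion (benzylic S becomes C2 R), which gives the 2,3-trans ring C while C3 is untouched.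

**Step 14**
Reactants: 21 (2R,3R)-2-[3,5-bis(benzyloxy)-4-methoxyphenyl]-3,5,6,7-tetramethoxychroman-4-one
Product: 22 (2R,3R)-2-(3,5-dihydroxy-4-methoxyphenyl)-3,5,6,7-tetramethoxychroman-4-one
Conditions: H2 (1 atm), 10% Pd/C, EtOAc, rt
Reagents that add atoms: none
Why: Catalytic hydrogenolysis of the two aryl benzyl ethers under neutral conditions should be much faster than cleavage of the cyclic benzylic C2–O1 bond or reduction of the ketone, and neither stereocentre takes part.

**Compound list**
1 | 3,4,5-trimethoxyphenol | COc1cc(O)cc(OC)c1OC | starting material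
2 | 2-bromo-3,4,5-trimethoxyphenol | COc1cc(O)c(Br)c(OC)c1OC | intermediate
3 | (2-bromo-3,4,5-trimethoxyphenoxy)trimethylsilane | COc1cc(O[Si](C)(C)C)c(Br)c(OC)c1OC | intermediate
4 | [2,3,4-trimethoxy-6-(trimethylsilyloxy)phenyl]lithium | COc1cc(O[Si](C)(C)C)c([Li])c(OC)c1OC | intermediate
5 | lithium 3,4,5-trimethoxy-2-(trimethylsilyl)phenoxide | [Li+].[O-]c1cc(OC)c(OC)c(OC)c1[Si](C)(C)C | intermediate
6 | 3,4,5-trimethoxy-2-(trimethylsilyl)phenyl trifluoromethanesulfonate | COc1cc(OS(=O)(=O)C(F)(F)F)c([Si](C)(C)C)c(OC)c1OC | intermediate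
7 | methyl 3,5-dihydroxy-4-methoxybenzoate | COC(=O)c1cc(O)c(OC)c(O)c1 | starting material
8 | methyl 3,5-bis(benzyloxy)-4-methoxybenzoate | COC(=O)c1cc(OCc2ccccc2)c(OC)c(OCc2ccccc2)c1 | intermediate
9 | [3,5-bis(benzyloxy)-4-methoxyphenyl]methanol | OCc1cc(OCc2ccccc2)c(OC)c(OCc2ccccc2)c1 | intermediate
10 | 3,5-bis(benzyloxy)-4-methoxybenzaldehyde | O=Cc1cc(OCc2ccccc2)c(OC)c(OCc2ccccc2)c1 | intermediate
11 | (R)-4-benzyloxazolidin-2-one | O=C1N[C@H](Cc2ccccc2)CO1 | starting material
12 | methoxyacetyl chloride | COCC(Cl)=O | starting material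
13 | (R)-4-benzyl-3-(2-methoxyacetyl)oxazolidin-2-one | COCC(=O)N1C(=O)OC[C@H]1Cc1ccccc1 | intermediate
14 | (R)-4-benzyl-3-[(Z)-1-(dibutylboryloxy)-2-methoxyvinyl]oxazolidin-2-one | CCCCB(CCCC)O/C(=C\OC)N1C(=O)OC[C@H]1Cc1ccccc1 | intermediate
15 | (R)-4-benzyl-3-[(2R,3S)-3-[3,5-bis(benzyloxy)-4-methoxyphenyl]-3-hydroxy-2-methoxypropanoyl]oxazolidin-2-one | O=C1OC[C@@H](Cc2ccccc2)N1C(=O)[C@H](OC)[C@@H](O)c1cc(OCc2ccccc2)c(OC)c(OCc2ccccc2)c1 | intermediate
16 | (R)-4-benzyl-3-[(2R,3S)-3-[3,5-bis(benzyloxy)-4-methoxyphenyl]-2-methoxy-3-(triisopropylsilyloxy)propanoyl]oxazolidin-2-one | O=C1OC[C@@H](Cc2ccccc2)N1C(=O)[C@H](OC)[C@@H](O[Si](C(C)C)(C(C)C)C(C)C)c1cc(OCc2ccccc2)c(OC)c(OCc2ccccc2)c1 | intermediate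
17 | (2R,3S)-3-[3,5-bis(benzyloxy)-4-methoxyphenyl]-2-methoxy-3-(triisopropylsilyloxy)propanoic acid | OC(=O)[C@H](OC)[C@@H](O[Si](C(C)C)(C(C)C)C(C)C)c1cc(OCc2ccccc2)c(OC)c(OCc2ccccc2)c1 | intermediate
18 | 3,4,5-trimethoxybenzyne (1,2-didehydro-3,4,5-trimethoxybenzene) | COC1=C(OC)C(OC)=CC#C1 | intermediate
19 | (2R,3S)-3-[3,5-bis(benzyloxy)-4-methoxyphenyl]-1-(2-hydroxy-4,5,6-trimethoxyphenyl)-2-methoxy-3-(triisopropylsilyloxy)propan-1-one | COc1cc(O)c(c(OC)c1OC)C(=O)[C@H](OC)[C@@H](O[Si](C(C)C)(C(C)C)C(C)C)c1cc(OCc2ccccc2)c(OC)c(OCc2ccccc2)c1 | intermediate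
20 | (2R,3S)-3-[3,5-bis(benzyloxy)-4-methoxyphenyl]-3-hydroxy-1-(2-hydroxy-4,5,6-trimethoxyphenyl)-2-methoxypropan-1-one | COc1cc(O)c(c(OC)c1OC)C(=O)[C@H](OC)[C@@H](O)c1cc(OCc2ccccc2)c(OC)c(OCc2ccccc2)c1 | intermediate
21 | (2R,3R)-2-[3,5-bis(benzyloxy)-4-methoxyphenyl]-3,5,6,7-tetramethoxychroman-4-one | COc1cc2c(c(OC)c1OC)C(=O)[C@H](OC)[C@@H](c1cc(OCc3ccccc3)c(OC)c(OCc3ccccc3)c1)O2 | intermediate
22 | (2R,3R)-2-(3,5-dihydroxy-4-methoxyphenyl)-3,5,6,7-tetramethoxychroman-4-one | COc1cc2c(c(OC)c1OC)C(=O)[C@H](OC)[C@@H](c1cc(O)c(OC)c(O)c1)O2 | target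

**Totals**
Total step count: 14. Longest linear sequence: 10 steps (4, 5, 6, 8, 9, 10, 11, 12, 13, 14).

**Steps most likely to fail, in falling order of risk**

Step 11. The aryl anion formed after O-arylation may be protonated before it transfers the acyl group, which would give the aryl ester in place of the ketone. Fluoride may also strip the silyl ether at 125 °C with retro-aldol cleavage, and the product phenoxide may add to a second aryne. The fallback joins the same two carbons by organolithium acylation without fluoride; it sets out from 17 and 2 and comes back at 19. Acid 17 would be coupled with N,O-dimethylhydroxylamine hydrochloride (EDC·HCl, HOBt, iPr2NEt, CH2Cl2) to give the Weinreb amide (2R,3S)-3-[3,5-bis(benzyloxy)-4-methoxyphenyl]-N,2-dimethoxy-N-methyl-3-(triisopropylsilyloxy)propanamide F1. Bromophenol 2 would be protected (MOMCl, iPr2NEt, CH2Cl2) as 2-bromo-3,4,5-trimethoxy-1-(methoxymethoxy)benzene F2. Bromine–lithium exchange on F2 (n-BuLi, THF, −78 °C) and addition of F1 should give (2R,3S)-3-[3,5-bis(benzyloxy)-4-methoxyphenyl]-2-methoxy-1-[4,5,6-trimethoxy-2-(methoxymethoxy)phenyl]-3-(triisopropylsilyloxy)propan-1-one F3. Aqueous HCl in MeOH/THF at 40 °C would then remove the aryl methoxymethyl group and return the route to 19.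

Step 13. The oxyphosphonium intermediate may undergo beta-elimination to the alpha-methoxychalcone, which destroys both stereocentres, and partial ionisation at the benzylic carbon would erode the inversion. The fallback separates activation from ring closure; it sets out from 19 and comes back at 21. The phenol of 19 would be acetylated (Ac2O, pyridine, DMAP) to 2-[(2R,3S)-3-[3,5-bis(benzyloxy)-4-methoxyphenyl]-2-methoxy-3-(triisopropylsilyloxy)propanoyl]-3,4,5-trimethoxyphenyl acetate F4. HF·pyridine would free the alcohol 2-[(2R,3S)-3-[3,5-bis(benzyloxy)-4-methoxyphenyl]-3-hydroxy-2-methoxypropanoyl]-3,4,5-trimethoxyphenyl acetate F5. Cold sulfonylation (MsCl, Et3N, CH2Cl2, −40 °C) would give 2-[(2R,3S)-3-[3,5-bis(benzyloxy)-4-methoxyphenyl]-2-methoxy-3-(methylsulfonyloxy)propanoyl]-3,4,5-trimethoxyphenyl acetate F6, used crude. K2CO3 in MeOH at 0 °C would cleave the aryl acetate, and the phenoxide so released (which also lowers the acidity of the alpha-hydrogen) should displace the mesylate by SN2 with inversion to give 21.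

Step 3. Butyllithium may attack silicon of the aryl silyl ether instead of bromine, and the silyl shift to a carbon flanked by two oxygen substituents may be incomplete or the aryllithium protonated, so that unsilylated aryl triflate results. The fallback installs silicon by directed ortho-metalation; it sets out from 1 and comes back at 6. Phenol 1 would be converted (isopropyl isocyanate, Et3N, CH2Cl2) into 3,4,5-trimethoxyphenyl N-isopropylcarbamate F7. In situ N-silylation (TBSOTf, TMEDA, Et2O), ortho-lithiation (n-BuLi, TMEDA, −78 °C), quenching with TMSCl and acidic work-up should give 3,4,5-trimethoxy-2-(trimethylsilyl)phenyl N-isopropylcarbamate F8. Carbamate cleavage (DBU, Et2NH, MeCN, 40 °C) followed by PhNTf2 in the same flask would give 6.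

**Further compounds**
F1 | step 11 | (2R,3S)-3-[3,5-bis(benzyloxy)-4-methoxyphenyl]-N,2-dimethoxy-N-methyl-3-(triisopropylsilyloxy)propanamide | CON(C)C(=O)[C@H](OC)[C@@H](O[Si](C(C)C)(C(C)C)C(C)C)c1cc(OCc2ccccc2)c(OC)c(OCc2ccccc2)c1
F2 | step 11 | 2-bromo-3,4,5-trimethoxy-1-(methoxymethoxy)benzene | COCOc1cc(OC)c(OC)c(OC)c1Br
F3 | step 11 | (2R,3S)-3-[3,5-bis(benzyloxy)-4-methoxyphenyl]-2-methoxy-1-[4,5,6-trimethoxy-2-(methoxymethoxy)phenyl]-3-(triisopropylsilyloxy)propan-1-one | COCOc1cc(OC)c(OC)c(OC)c1C(=O)[C@H](OC)[C@@H](O[Si](C(C)C)(C(C)C)C(C)C)c1cc(OCc2ccccc2)c(OC)c(OCc2ccccc2)c1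
F4 | step 13 | 2-[(2R,3S)-3-[3,5-bis(benzyloxy)-4-methoxyphenyl]-2-methoxy-3-(triisopropylsilyloxy)propanoyl]-3,4,5-trimethoxyphenyl acetate | CC(=O)Oc1cc(OC)c(OC)c(OC)c1C(=O)[C@H](OC)[C@@H](O[Si](C(C)C)(C(C)C)C(C)C)c1cc(OCc2ccccc2)c(OC)c(OCc2ccccc2)c1
F5 | step 13 | 2-[(2R,3S)-3-[3,5-bis(benzyloxy)-4-methoxyphenyl]-3-hydroxy-2-methoxypropanoyl]-3,4,5-trimethoxyphenyl acetate | CC(=O)Oc1cc(OC)c(OC)c(OC)c1C(=O)[C@H](OC)[C@@H](O)c1cc(OCc2ccccc2)c(OC)c(OCc2ccccc2)c1
F6 | step 13 | 2-[(2R,3S)-3-[3,5-bis(benzyloxy)-4-methoxyphenyl]-2-methoxy-3-(methylsulfonyloxy)propanoyl]-3,4,5-trimethoxyphenyl acetate | CC(=O)Oc1cc(OC)c(OC)c(OC)c1C(=O)[C@H](OC)[C@@H](OS(C)(=O)=O)c1cc(OCc2ccccc2)c(OC)c(OCc2ccccc2)c1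
F7 | step 3 | 3,4,5-trimethoxyphenyl N-isopropylcarbamate | CC(C)NC(=O)Oc1cc(OC)c(OC)c(OC)c1
F8 | step 3 | 3,4,5-trimethoxy-2-(trimethylsilyl)phenyl N-isopropylcarbamate | CC(C)NC(=O)Oc1cc(OC)c(OC)c(OC)c1[Si](C)(C)C
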